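**Assumption:** clerodane numbering and α/β descriptors are used for all bicyclic intermediates (α = face of C19/C20 in the target, β = face of H‑10). The route is a proposal built from known reaction types; selectivities are predictions, not experimental results.

## Retrosynthetic overview

1. Target ⇐ 4α,18‑epoxide (chloride opening last); butenolide ⇐ 3‑furyl group; C12 carbinol ⇐ CBS reduction of a furyl ketone made by opening a C12→O1 δ‑lactone.
2. 1β‑OH and H‑10β ⇐ β‑face hydroboration of a Δ1(10) alkene; epoxide ⇐ C4 ketone (sulfonium ylide).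
3. Key step: quaternary C5 with C19 ⇐ [2,3]‑Wittig–Still rearrangement of a Δ5(10)‑1α‑stannylmethyl ether, which moves chirality from C1 to C5 and places C19 syn to Me‑20.
4. Δ5(10)‑octalin ⇐ Saegusa oxidation of the Diels–Alder adduct of a ring‑A 2‑silyloxy diene with tiglic aldehyde (sets C8/C9 from the C1 stereocentre).
5. Ring order: ring A (commercial enone ketal, CBS) → ring B (intermolecular Diels–Alder) → butenolide ring (from furan) last.

## Route

**Step 1**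
Reactants: 1, 1,4‑dioxaspiro[4.5]dec‑6‑en‑8‑one
Product: 2, (S)‑1,4‑dioxaspiro[4.5]dec‑6‑en‑8‑ol
Conditions: (R)‑Me‑CBS (10 mol %), BH3·SMe2, THF, −20 °C
Reagents that add atoms: none
Why: CBS reduction with the C=C side as the large group gives the (S)‑allylic alcohol (future C1).

**Step 2**
Reactants: 2
Product: 3, (S)‑8‑[(4‑methoxybenzyl)oxy]‑1,4‑dioxaspiro[4.5]dec‑6‑ene
Conditions: NaH, PMBCl, TBAI (cat.), THF/DMF, 0 °C → rt
Reagents that add atoms: 4‑methoxybenzyl chloride, COc1ccc(CCl)cc1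
Why: Williamson etherification; the stereocentre is untouched.

**Step 3**
Reactants: 3
Product: 4, (S)‑4‑[(4‑methoxybenzyl)oxy]cyclohex‑2‑en‑1‑one
Conditions: PPTS, acetone/H2O, 50 °C
Reagents that add atoms: water, O
Why: Hydrolysis of the allylic ketal transposes the enone so that the carbon next to the new carbonyl (future C5) can be functionalised.

**Step 4**
Reactants: 4
Product: 5, (S)‑2‑iodo‑4‑[(4‑methoxybenzyl)oxy]cyclohex‑2‑en‑1‑one
Conditions: I2, pyridine/CH2Cl2, rt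
Reagents that add atoms: iodine, II
Why: Johnson α‑iodination of an enone (pyridine addition–iodination–elimination).

**Step 5**
Reactants: 5
Product: 6, (S)‑6‑iodo‑8‑[(4‑methoxybenzyl)oxy]‑1,4‑dioxaspiro[4.5]dec‑6‑ene
Conditions: (TMSOCH2)2, TMSOTf (cat.), CH2Cl2, −78 → −20 °C
Reagents that add atoms: 1,2‑bis(trimethylsilyloxy)ethane, C[Si](C)(C)OCCO[Si](C)(C)C
Why: Noyori ketalisation masks the future C4 ketone as a carbon with no hydrogens, which later forces the Saegusa elimination toward C10.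

**Step 6**
Reactants: 6
Product: 7, 1‑[(S)‑8‑[(4‑methoxybenzyl)oxy]‑1,4‑dioxaspiro[4.5]dec‑6‑en‑6‑yl]ethan‑1‑one
Conditions: t‑BuLi (2.1 eq), THF, −78 °C; then MeC(O)N(OMe)Me
Reagents that add atoms: N‑methoxy‑N‑methylacetamide, CC(=O)N(C)OC
Why: Iodine–lithium exchange gives a stable 2‑lithio enone ketal, which is acylated once by the Weinreb amide (C6/C7 installed).

**Step 7**
Reactants: 7
Product: 8, 2‑silyloxy diene: tert‑butyldimethylsilyl enol ether of 7 (CH2=C(OTBS)– on C5)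
Conditions: LDA, THF, −78 °C; then TBSOTf
Reagents that add atoms: TBSOTf, CC(C)(C)[Si](C)(C)OS(=O)(=O)C(F)(F)F
Why: Kinetic deprotonation of the methyl ketone and O‑silylation give the cross‑conjugated diene.

**Step 8**
Reactants: 8; 9, (E)‑2‑methylbut‑2‑enal (tiglic aldehyde)
Product: 10, Diels–Alder adduct: 1α‑OPMB, 4,4‑ethylenedioxy, 6‑OTBS‑Δ5(6), 8α‑Me, 9α‑Me, 9β‑CHO, 10α‑H octalin
Conditions: Me2AlCl, CH2Cl2, −78 → −40 °C
Reagents that add atoms: none
Why: Lewis‑acid Diels–Alder: the 2‑silyloxy group fixes regiochemistry (C7–C8 and C10–C9 bonds), the (E)‑dienophile keeps Me‑17/Me‑20 cis, and an endo‑CHO approach anti to the pseudo‑axial C1‑OPMB sets C8 and C9 with Me‑20 syn to O‑1 (the C10 centre is erased in Step 10).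

**Step 9**
Reactants: 10
Product: 11, as 10 but 9β‑vinyl (C11=C12) in place of CHO
Conditions: Ph3PCH3Br, KOtBu, THF, 0 °C → rt
Reagents that add atoms: methyltriphenylphosphonium bromide, C[P+](c1ccccc1)(c1ccccc1)c1ccccc1.[Br-]
Why: Wittig methylenation of a non‑enolisable aldehyde adds C12; the silyl enol ether tolerates the ylide.

**Step 10**
Reactants: 11
Product: 12, Δ5(10)‑6‑one: 1α‑OPMB, 4,4‑ethylenedioxy, 8α,9α‑dimethyl, 9β‑vinyl
Conditions: Pd(OAc)2, MeCN, rt → 40 °C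
Reagents that add atoms: none
Why: Saegusa–Ito oxidation; β‑hydride elimination can only use H‑10 because C4 carries no hydrogen, giving the ring‑fusion enone.

**Step 11**
Reactants: 12
Product: 13, 6α‑alcohol (6S) of 12
Conditions: (R)‑Me‑CBS, catecholborane, toluene, −78 → −40 °C
Reagents that add atoms: none
Why: Reagent‑controlled CBS 1,2‑reduction (alkenyl side large) sets C6; catecholborane leaves the vinyl group alone.

**Step 12**
Reactants: 13
Product: 14, 6α‑OTBS ether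
Conditions: TBSOTf, 2,6‑lutidine, CH2Cl2, −78 °C
Reagents that add atoms: TBSOTf, CC(C)(C)[Si](C)(C)OS(=O)(=O)C(F)(F)F
Why: Silylation of a hindered secondary alcohol.

**Step 13**
Reactants: 14
Product: 15, 1α‑alcohol (PMB removed)
Conditions: DDQ, CH2Cl2/pH 7 buffer, 0 °C
Reagents that add atoms: none
Why: Oxidative PMB cleavage, orthogonal to TBS and ketal.

**Step 14**
Reactants: 15
Product: 16, 1α‑O‑CH2SnBu3 ether
Conditions: KH, Bu3SnCH2I, 18‑crown‑6 (cat.), THF, 0 °C → rt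
Reagents that add atoms: tributyl(iodomethyl)stannane, CCCC[Sn](CCCC)(CCCC)CI
Why: Williamson etherification gives the Still precursor.

**Step 15**
Reactants: 16
Product: 17, Δ1(10)‑alkene with quaternary C5: 5α‑CH2OTBS (C19), 6α‑OTBS, 4,4‑ethylenedioxy, 8α,9α‑dimethyl, 9β‑vinyl
Conditions: n‑BuLi, THF, −78 → −30 °C; then TBSOTf, 2,6‑lutidine
Reagents that add atoms: TBSOTf, CC(C)(C)[Si](C)(C)OS(=O)(=O)C(F)(F)F
Why: Sn–Li exchange then suprafacial [2,3]‑Wittig–Still rearrangement delivers CH2O– from the pseudo‑axial 1α‑oxygen to the α face of C5 (syn to Me‑20, the relationship that intermolecular alkylation would disfavour); the alkoxide is silylated in the same pot.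

**Step 16**
Reactants: 17
Product: 18, trans‑decalin diol: 1β‑OH, 10β‑H, 9β‑CH2CH2OH (C12‑OH), bis‑TBS, C4 ketal
Conditions: BH3·THF (excess), 0 °C → rt; then NaOH, H2O2
Reagents that add atoms: hydrogen peroxide, OO
Why: Hydroboration–oxidation: the vinyl group gives the primary C12 alcohol, and syn addition to C1=C10 from the β face (opposite C19 and Me‑20, helped by delivery from the C12 borane) sets 10β‑H and equatorial 1β‑OH.

**Step 17**
Reactants: 18
Product: 19, C4 ketone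
Conditions: PPTS (cat.), wet acetone, 45 °C
Reagents that add atoms: water, O
Why: Mild ketal hydrolysis; the hindered TBS ethers survive.

**Step 18**
Reactants: 19
Product: 20, 4α,18‑spiro‑epoxide (O α, CH2 β), diol
Conditions: Me3S+ I−, KHMDS (excess), THF, −10 → 0 °C
Reagents that add atoms: trimethylsulfonium iodide, C[S+](C)C.[I-]
Why: Corey–Chaykovsky epoxidation; the sulfonium ylide attacks axially from the β face, so CH2 is axial (β) and oxygen equatorial (α), setting C4.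

**Step 19**
Reactants: 20
Product: 21, δ‑lactone C12(=O)–O–C1
Conditions: TEMPO (cat.), PhI(OAc)2, CH2Cl2, rt
Reagents that add atoms: none
Why: Primary‑selective TEMPO oxidation; the aldehyde closes on the nearby 1β‑OH to a lactol that is oxidised on to the lactone.

**Step 20**
Reactants: 21; 22, 3‑bromofuran (as 3‑furyllithium)
Product: 23, 12‑(3‑furyl) ketone with free 1β‑OH (may equilibrate with its hemiketal)
Conditions: 22, n‑BuLi, THF, −78 °C; then 21, −78 °C; NH4Cl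
Reagents that add atoms: none
Why: Single addition of the aryllithium to the lactone; the tetrahedral alkoxide is stable at −78 °C and opens to the ketone on work‑up.

**Step 21**
Reactants: 23
Product: 24, (12S)‑furyl carbinol, 1β,12‑diol
Conditions: (R)‑Me‑CBS, BH3·SMe2, THF, −30 °C
Reagents that add atoms: none
Why: CBS reduction of a heteroaryl ketone (furyl large, CH2 small) sets C12 as S.

**Step 22**
Reactants: 24; 25, (S)‑2‑methylbutanoic anhydride
Product: 26, 1β,12‑bis[(S)‑2‑methylbutanoate]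
Conditions: DMAP, Et3N, CH2Cl2, rt → 40 °C
Reagents that add atoms: none
Why: DMAP‑catalysed acylation with the anhydride avoids ketene formation, so the α‑stereocentres of the acyl groups are kept.

**Step 23**
Reactants: 26
Product: 27, 6α,19‑diol
Conditions: TBAF, AcOH, THF, rt → 40 °C
Reagents that add atoms: none
Why: Buffered fluoride desilylation; esters, furan and epoxide are stable.

**Step 24**
Reactants: 27
Product: 28, 6α,19‑diacetate
Conditions: Ac2O, pyridine, DMAP, rt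
Reagents that add atoms: acetic anhydride, CC(=O)OC(C)=O
Why: Standard acetylation.

**Step 25**
Reactants: 28
Product: 29, γ‑hydroxybutenolide (5‑hydroxy‑4‑substituted furan‑2(5H)‑one, hemiacetal epimers)
Conditions: O2, hν, rose bengal, i‑Pr2NEt, CH2Cl2, −78 °C
Reagents that add atoms: oxygen, O=O
Why: Singlet‑oxygen [4+2] on the 3‑substituted furan; the hindered base removes the less hindered endoperoxide proton, placing the carbonyl distal to the side chain.

**Step 26**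
Reactants: 29
Product: 30, butenolide 4α,18‑epoxide
Conditions: NaBH4, EtOH, 0 °C; then AcOH
Reagents that add atoms: none
Why: Reduction of the masked aldehyde and relactonisation give the β‑substituted butenolide; esters survive at 0 °C.

**Step 27**
Reactants: 30
Product: 31, ajugaciliatin A
Conditions: LiCl, AcOH, THF, rt
Reagents that add atoms: lithium chloride, [Li+].[Cl-]
Why: Acid‑assisted SN2 opening of the epoxide at the primary C18 by chloride leaves the 4α tertiary alcohol with C4 unchanged.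

## Compound list

1 | 1,4‑dioxaspiro[4.5]dec‑6‑en‑8‑one | O=C1C=CC2(CC1)OCCO2 | starting material
2 | (S)‑1,4‑dioxaspiro[4.5]dec‑6‑en‑8‑ol | O[C@@H]1C=CC2(CC1)OCCO2 | intermediate
3 | (S)‑8‑(PMB‑oxy)‑1,4‑dioxaspiro[4.5]dec‑6‑ene | COc1ccc(CO[C@@H]2C=CC3(CC2)OCCO3)cc1 | intermediate
4 | (S)‑4‑(PMB‑oxy)cyclohex‑2‑en‑1‑one | COc1ccc(CO[C@@H]2C=CC(=O)CC2)cc1 | intermediate
5 | (S)‑2‑iodo‑4‑(PMB‑oxy)cyclohex‑2‑en‑1‑one | COc1ccc(CO[C@@H]2C=C(I)C(=O)CC2)cc1 | intermediate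
6 | (S)‑6‑iodo‑8‑(PMB‑oxy)‑1,4‑dioxaspiro[4.5]dec‑6‑ene | COc1ccc(CO[C@@H]2C=C(I)C3(CC2)OCCO3)cc1 | intermediate
7 | 6‑acetyl‑(S)‑8‑(PMB‑oxy)‑1,4‑dioxaspiro[4.5]dec‑6‑ene | COc1ccc(CO[C@@H]2C=C(C(C)=O)C3(CC2)OCCO3)cc1 | intermediate
8 | 2‑(TBSO) diene from 7 | COc1ccc(CO[C@@H]2C=C(C(=C)O[Si](C)(C)C(C)(C)C)C3(CC2)OCCO3)cc1 | intermediate
9 | (E)‑2‑methylbut‑2‑enal | C/C=C(\C)C=O | starting material
10 | Diels–Alder adduct (1α‑OPMB, 6‑OTBS‑Δ5(6), 9β‑CHO, 10α‑H) | O=C[C@@]1(C)[C@H](C)CC(O[Si](C)(C)C(C)(C)C)=C2[C@H]1[C@@H](OCc3ccc(OC)cc3)CCC24OCCO4 | intermediate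
11 | 9β‑vinyl silyl enol ether | C=C[C@@]1(C)[C@H](C)CC(O[Si](C)(C)C(C)(C)C)=C2[C@H]1[C@@H](OCc3ccc(OC)cc3)CCC24OCCO4 | intermediate
12 | Δ5(10)‑6‑one | C=C[C@@]1(C)[C@H](C)CC(=O)C2=C1[C@@H](OCc3ccc(OC)cc3)CCC24OCCO4 | intermediate
13 | 6α‑alcohol | C=C[C@@]1(C)[C@H](C)C[C@H](O)C2=C1[C@@H](OCc3ccc(OC)cc3)CCC24OCCO4 | intermediate
14 | 6α‑OTBS, 1α‑OPMB | C=C[C@@]1(C)[C@H](C)C[C@H](O[Si](C)(C)C(C)(C)C)C2=C1[C@@H](OCc3ccc(OC)cc3)CCC24OCCO4 | intermediate
15 | 6α‑OTBS, 1α‑OH | C=C[C@@]1(C)[C@H](C)C[C@H](O[Si](C)(C)C(C)(C)C)C2=C1[C@@H](O)CCC24OCCO4 | intermediate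
16 | 1α‑O‑CH2SnBu3 ether | C=C[C@@]1(C)[C@H](C)C[C@H](O[Si](C)(C)C(C)(C)C)C2=C1[C@@H](OC[Sn](CCCC)(CCCC)CCCC)CCC24OCCO4 | intermediate
17 | Δ1(10), 5α‑CH2OTBS, 6α‑OTBS | C=C[C@@]1(C)[C@H](C)C[C@H](O[Si](C)(C)C(C)(C)C)[C@]2(CO[Si](C)(C)C(C)(C)C)C1=CCCC23OCCO3 | intermediate
18 | 1β,12‑diol, trans‑decalin, C4 ketal | OCC[C@@]1(C)[C@H](C)C[C@H](O[Si](C)(C)C(C)(C)C)[C@]2(CO[Si](C)(C)C(C)(C)C)[C@@H]1[C@H](O)CCC23OCCO3 | intermediate
19 | 1β,12‑diol, C4 ketone | OCC[C@@]1(C)[C@H](C)C[C@H](O[Si](C)(C)C(C)(C)C)[C@]2(CO[Si](C)(C)C(C)(C)C)[C@@H]1[C@H](O)CCC2=O | intermediate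
20 | 1β,12‑diol, 4α,18‑epoxide | OCC[C@@]1(C)[C@H](C)C[C@H](O[Si](C)(C)C(C)(C)C)[C@]2(CO[Si](C)(C)C(C)(C)C)[C@@H]1[C@H](O)CC[C@]23CO3 | intermediate
21 | 12→1 δ‑lactone | O=C1C[C@@]2(C)[C@H](C)C[C@H](O[Si](C)(C)C(C)(C)C)[C@]3(CO[Si](C)(C)C(C)(C)C)[C@@H]2[C@H](O1)CC[C@]34CO4 | intermediate
22 | 3‑bromofuran | Brc1ccoc1 | starting material
23 | 12‑(3‑furyl) ketone, 1β‑OH | O=C(C[C@@]1(C)[C@H](C)C[C@H](O[Si](C)(C)C(C)(C)C)[C@]2(CO[Si](C)(C)C(C)(C)C)[C@@H]1[C@H](O)CC[C@]23CO3)c4ccoc4 | intermediate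
24 | (12S)‑furyl carbinol, 1β‑OH | O[C@@H](C[C@@]1(C)[C@H](C)C[C@H](O[Si](C)(C)C(C)(C)C)[C@]2(CO[Si](C)(C)C(C)(C)C)[C@@H]1[C@H](O)CC[C@]23CO3)c4ccoc4 | intermediate
25 | (S)‑2‑methylbutanoic anhydride | CC[C@H](C)C(=O)OC(=O)[C@@H](C)CC | starting material
26 | 1,12‑bis[(S)‑2‑methylbutanoate], bis‑TBS | CC[C@H](C)C(=O)O[C@@H](C[C@@]1(C)[C@H](C)C[C@H](O[Si](C)(C)C(C)(C)C)[C@]2(CO[Si](C)(C)C(C)(C)C)[C@@H]1[C@H](OC(=O)[C@@H](C)CC)CC[C@]23CO3)c4ccoc4 | intermediate
27 | 6α,19‑diol | CC[C@H](C)C(=O)O[C@@H](C[C@@]1(C)[C@H](C)C[C@H](O)[C@]2(CO)[C@@H]1[C@H](OC(=O)[C@@H](C)CC)CC[C@]23CO3)c4ccoc4 | intermediate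
28 | 6α,19‑diacetate (furan) | CC[C@H](C)C(=O)O[C@@H](C[C@@]1(C)[C@H](C)C[C@H](OC(C)=O)[C@]2(COC(C)=O)[C@@H]1[C@H](OC(=O)[C@@H](C)CC)CC[C@]23CO3)c4ccoc4 | intermediate
29 | γ‑hydroxybutenolide | CC[C@H](C)C(=O)O[C@@H](C[C@@]1(C)[C@H](C)C[C@H](OC(C)=O)[C@]2(COC(C)=O)[C@@H]1[C@H](OC(=O)[C@@H](C)CC)CC[C@]23CO3)C4=CC(=O)OC4O | intermediate
30 | butenolide 4α,18‑epoxide | CC[C@H](C)C(=O)O[C@@H](C[C@@]1(C)[C@H](C)C[C@H](OC(C)=O)[C@]2(COC(C)=O)[C@@H]1[C@H](OC(=O)[C@@H](C)CC)CC[C@]23CO3)C4=CC(=O)OC4 | intermediate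
31 | ajugaciliatin A | CC[C@H](C)C(=O)O[C@@H](C[C@@]1(C)[C@H](C)C[C@H](OC(C)=O)[C@]2(COC(C)=O)[C@@H]1[C@H](OC(=O)[C@@H](C)CC)CC[C@]2(O)CCl)C1=CC(=O)OC1 | target

## Summary

Total steps: 27. Longest linear sequence: 27 (from compound 1).

Steps most likely to fail, each with a fallback:

1. **Step 8 (Diels–Alder: reactivity of the hindered partners and the endo/anti selectivity that links C1 to C8/C9).** Fallback: build ring B first by a catalyst‑controlled Rawal aminosiloxydiene/tiglic aldehyde Diels–Alder (Cr–salen), giving 4‑formyl‑4,5‑dimethylcyclohexenone; then annulate ring A onto C5/C10 and set the 1α‑carbinol afterwards by CBS reduction of the Δ5(10)‑1‑one.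
2. **Step 15 ([2,3]‑Wittig–Still forming quaternary C5 next to the ketal).** Fallback: oxidise 15 to the Δ5(10)‑1‑one, attach BrCH2SiMe2– to the 6α‑OH and run a Stork silicon‑tethered 5‑exo radical conjugate addition (Bu3SnH/AIBN). Tamao oxidation then gives the 6α,19‑diol, and the C1 ketone is reduced to the equatorial 1β‑ol with dissolving metal.
3. **Step 18 (ylide addition to the neopentyl C4 ketone: enolisation or wrong face).** Fallback: Takai–Lombardo methylenation to the 4(18)‑exocyclic alkene, free the C19‑OH, and use it to direct VO(acac)2/TBHP epoxidation to the α face.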